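The constants used here were chosen freely; what happens was integrated by code.

- Which flask ends with the most left-handed product, and how much does each hold at the end?

common to all: left-handed substrate 20 mM; solid reagent 24.0 mM; free catalyst 1.8 mM; right-handed substrate 20 mM; time 20 h

| charge | remark | temperature |
|---|---|---|
| maple | at 90 °C until 10 h, from then on at 110 °C |  |
| elm |  | 90 °C |
| alder |  | 110 °C |

- which flask leads in amount of left-handed product, in percent of the left-handed substrate and right-handed substrate together charged ("all alike" within 1.5 percentage points) (maple / elm / alder / all alike)
- how much left-handed product is there at the end, in percent of the left-handed substrate and right-handed substrate together charged: maple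
- how much left-handed product is there at the end, in percent of the left-handed substrate and right-handed substrate together charged: elm
- how much left-handed product is there at the end, in percent of the left-handed substrate and right-handed substrate together charged: alder

- free catalyst is single-handed; left-handed substrate and right-handed substrate are mirror images of each other, charged as a racemate, each of them at the stated concentration
- given per volume of solution although it is solid: solid reagent
- constants are those at 110 °C; use the activation energies and enthalpies for any other temperature
- at the start none of the solid reagent is in solution

    free catalyst + right-handed substrate ⇌ catalyst intermediate B (K1 = 110 M⁻¹, k1 = 14000 M⁻¹ h⁻¹, Ea1 = 58.0 kJ mol⁻¹, ΔH1 = −56.0 kJ mol⁻¹)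
    partner → decomposition product (k2 = 8.2 × 10⁻⁴ h⁻¹, Ea2 = 129 kJ mol⁻¹)
    partner + catalyst intermediate B → free catalyst + right-handed product (k3 = 5.5 M⁻¹ h⁻¹, Ea3 = 96.0 kJ mol⁻¹)
    partner + catalyst intermediate A → free catalyst + left-handed product (k4 = 200 M⁻¹ h⁻¹, Ea4 = 68.0 kJ mol⁻¹)
    solid reagent ⇌ partner, rate k5*(cs5 - [partner]) while solid is left; crystals form when [partner] > cs5 (cs5 = 17 mM, k5 = 0.16 h⁻¹)
    free catalyst + left-handed substrate ⇌ catalyst intermediate A (K6 = 27 M⁻¹, k6 = 7000 M⁻¹ h⁻¹, Ea6 = 39.0 kJ mol⁻¹, ΔH6 = 16.0 kJ mol⁻¹)
    (constants at 110 °C)

- I draw alder first, at 110 °C, because its constants stand as given.
- The left-handed substrate binds the catalyst at 140 h⁻¹, while intermediate A goes on at less than 3.40 h⁻¹, so I treat both bindings as balanced.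
- The catalyst then divides by the denominator 3.74. At the start, 14.4 % of it is intermediate A and 58.8 % is intermediate B, the resting state.
- [partner] starts at zero and climbs with a slope of 2.72 mM h⁻¹, the dissolution rate.
- Intermediate A consumes partner with a first-order constant of 0.0520 h⁻¹. I leave out the intermediate B route, which uses 0.112 as much partner.
- So in alder the knee of the curve comes at about 4.72 h. The level is 12.8 mM, below the solubility, so no crystals form.
- I replace this curve by its mean over the run, 9.85 mM.
- That mean dissolves 22.9 mM of the 24.0 mM charged, so the solid reagent lasts through the run in alder.
- A first pass puts the mean [left-handed substrate] near 16.0 mM, which lowers the denominator to 3.63.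
- My carried quantity is the mean pseudo-first-order constant of the left-handed substrate: the rate constant on intermediate A, times mean [partner], times the catalyst charged, times the binding constant, over the denominator. For alder it is 0.0264 h⁻¹.
- Over the run this gives 20.5 % left-handed product in alder.
- At 90 °C the product-forming step on intermediate A is about 3.24 times slower, and the binding constant drops to 20.5 M⁻¹. So I rank alder first, maple second and elm last, without figures for the latter two.
- The forecast names alder, with 15.9 % in maple, 3.7 % in elm and 21.5 % in alder, which is above my figure, and it “treated both catalyst intermediates as pre-equilibrated”.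
- The simulation puts alder ahead, with 15.9 % in maple, 3.72 % in elm and 21.1 % in alder, so my mean misses alder by 0.60 percentage points.
- Alder has not come to rest at 20.0 h. Its end state holds partner at 13.1 mM, catalyst intermediate A at 9.35 % of the catalyst charged, and left-handed substrate at 28.5 % of both substrates charged. These make the constant read 0.0386 h⁻¹, a half-life of 18.0 h. A neighbour of alder with 0.45 mM of free catalyst relaxes at 0.173 h⁻¹. On the starting denominator its constant is 0.00736 h⁻¹, which gives 6.84 %, and the neighbour holds 6.88 %. At 200 h alder holds 45.6 % left-handed product, with [partner] down to 0.544 mM.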